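The numbers in the tables are simulated from invented constants, noise included.

You cannot take more complex with one exchanged out of this flask than its incoming ligand can make: 50.0% of the starting complex charged, or half. The ligand is the limiting reagent, with [incoming ligand] at 0.400 M against [starting complex] at 0.80 M.

| flask | starting complex | incoming ligand | remark | time |
|---|---|---|---|---|
| delta | 0.80 M | 0.40 M | the very flask that is asked about, followed so far |  |
| flask | 0.80 M | 0.400 M |  | 6.0 h |

- delta (time / h: complex with one exchanged / %, starting complex / %): 0.200: 2, 95; 0.417: 5, 93; 1.00: 10, 87; 2.50: 16, 76

(each reading ± 1.5 percentage points)

- the numbers in the tables scatter with a standard deviation of 1.5 percentage points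

- equivalents of incoming ligand to starting complex, everything else as given, that leave most complex with one exchanged at 6.0 h
- the amount of complex with one exchanged then, in percent of the starting complex charged
- the amount of complex with one exchanged with the amounts as given

The delta run has the same charges as this flask. Call the net yield the points of complex with one exchanged gained per point of starting complex lost. It reads as follows:

up to 1.00 h: 0.769

from there to 2.50 h: 0.545

Now take two extremes for 6.0 h. If the net yield fell to zero after the last reading, the flask stays at 16%. If it held at the later value while starting complex fell to 50.0%, the level reached if each incoming ligand took up one starting complex, you get: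

16% + 0.545 × (76% − 50.0%) = 30.2%

The net yield reads lower in the later stretch, so I expect the flask nearer the lower end, though these readings carry a scatter of 1.5 points.

The forecast gives 18.2% as charged, and 19.2% at 0.73 equiv, on the ground that “The second exchange is faster than the first.”

The flask as charged gives 16.5%, and the best charge is 1.24 equiv, which gives 24.0%, so the forecast's equivalents are low by a factor of 1.70.

complex with three exchanged + incoming ligand → leaving ligand + complex with four exchanged (k = 0.0309 M⁻¹ h⁻¹); starting complex + complex with one exchanged → side product (k = 0.218 M⁻¹ h⁻¹); starting complex + incoming ligand → leaving ligand + complex with one exchanged (k = 0.338 M⁻¹ h⁻¹); complex with two exchanged + incoming ligand → leaving ligand + complex with three exchanged (k = 0.0411 M⁻¹ h⁻¹); complex with one exchanged + incoming ligand → leaving ligand + complex with two exchanged (k = 0.395 M⁻¹ h⁻¹) Complex with one exchanged is made 2.27 times as fast as it is used up at 1.64 h, but 0.795 times as fast at 6.00 h. The flask's net yield from 3.00 h to 6.00 h is 0.0289. Left until 25 h, the same flask holds 6.35%, a net yield after 6.00 h of −0.430.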